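The target is taken apart at its four C–Br bonds. In ring A (the phenol ring: C1 carries OH, C2 the ether oxygen) and ring B (C1' on that oxygen), C5, C2' and C4' lie para or ortho to the bridging oxygen, whereas C5 is meta to the hydroxyl and only C6 is ortho to it. With the hydroxyl silenced as a methanesulfonate, the diaryl ether oxygen becomes the only strong donor, so a single bromination of 2-phenoxyphenyl methanesulfonate should install all three of those bromines. Unmasking then returns the phenol, which directs the last bromine to C6.

Key step: step 2

Remark on the chemistry: the target has no stereocentre, so no configuration has to be set; 2-phenoxyphenol and methanesulfonyl chloride are taken as commercial.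

Step 1
Reactants: 1 2-phenoxyphenol; 2 methanesulfonyl chloride
Product: 3 2-phenoxyphenyl methanesulfonate
Conditions: MsCl (1.2 equiv), Et3N (1.5 equiv), CH2Cl2, 0 °C to rt
Reagents that add atoms: methanesulfonyl chloride (compound 2), CS(=O)(=O)Cl
Why: O-Sulfonylation of a phenol with a sulfonyl chloride and a tertiary amine is routine, and the sulfonyl group draws the lone pairs of the C1 oxygen away from ring A, which is what the next step requires.

Step 2
Reactants: 3 2-phenoxyphenyl methanesulfonate
Product: 6 5-bromo-2-(2,4-dibromophenoxy)phenyl methanesulfonate, via monobromide 4 (not isolated), via dibromide 5 (not isolated)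
Conditions: Br2 (3.05 equiv), FeBr3 (5 mol%), CH2Cl2, 0 °C to 40 °C, dark
Reagents that add atoms: bromine, BrBr
Why: Three successive electrophilic aromatic substitutions, each through an arenium ion; the closest known reaction type is the bromination of diaryl ethers para and then ortho to the bridging oxygen, carried out on an aryl sulfonate that stays passive. Ring B carries no withdrawing group and should react first at C4' (4), ring A follows at C5, para to the ether oxygen (5), and the FeBr3-assisted third substitution enters ring B at C2'. No ring is closed and no stereocentre arises. On ring A the step needs C5 and not C4 or C3: the sulfonyloxy oxygen at C1 is a net deactivator, so C4 (para to it, only meta to the ether oxygen) is switched off, and C3 is the crowded ortho position of an ether that prefers para attack. The step must also stop at three bromines: every site then left is meta to two withdrawing groups (C6' to both ring-B bromines, C3 to C5–Br and the sulfonate), so with 3.05 equivalents of Br2 a fourth substitution should be much slower. The methanesulfonate does not react with Br2, HBr or FeBr3.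

Step 3
Reactants: 6 5-bromo-2-(2,4-dibromophenoxy)phenyl methanesulfonate
Product: 8 5-bromo-2-(2,4-dibromophenoxy)phenol, via sodium phenolate 7 (not isolated)
Conditions: NaOH (aq, 4 equiv), 1,4-dioxane, 80 °C; then HCl (aq)
Reagents that add atoms: none
Why: Alkaline hydrolysis of an aryl sulfonate ester, in which hydroxide cleaves the S–O bond and expels a phenolate made a good leaving group by its bromine and aryloxy substituents, while unactivated aryl bromides and the diaryl ether do not react with aqueous hydroxide at this temperature.

Step 4
Reactants: 8 5-bromo-2-(2,4-dibromophenoxy)phenol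
Product: 9 2,3-dibromo-6-(2,4-dibromophenoxy)phenol (the target)
Conditions: Br2 (1.0 equiv), t-BuNH2 (2.0 equiv), toluene/CH2Cl2, −70 °C to rt
Reagents that add atoms: bromine, BrBr
Why: Amine-mediated ortho-bromination of a phenol, in which N-bromo-tert-butylamine formed in the flask hydrogen-bonds to the OH and hands bromine to the neighbouring carbon; C2 is occupied, so C6 is the only ortho site, and the low temperature and non-polar medium suppress the free-Br2 pathway that would attack C4, para to the hydroxyl.

Compound list
1 | 2-phenoxyphenol | Oc1ccccc1Oc1ccccc1 | starting material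
2 | methanesulfonyl chloride | CS(=O)(=O)Cl | starting material
3 | 2-phenoxyphenyl methanesulfonate | CS(=O)(=O)Oc1ccccc1Oc1ccccc1 | intermediate
4 | 2-(4-bromophenoxy)phenyl methanesulfonate | CS(=O)(=O)Oc1ccccc1Oc1ccc(Br)cc1 | intermediate
5 | 5-bromo-2-(4-bromophenoxy)phenyl methanesulfonate | CS(=O)(=O)Oc1cc(Br)ccc1Oc1ccc(Br)cc1 | intermediate
6 | 5-bromo-2-(2,4-dibromophenoxy)phenyl methanesulfonate | CS(=O)(=O)Oc1cc(Br)ccc1Oc1ccc(Br)cc1Br | intermediate
7 | sodium 5-bromo-2-(2,4-dibromophenoxy)phenolate | [Na+].[O-]c1cc(Br)ccc1Oc1ccc(Br)cc1Br | intermediate
8 | 5-bromo-2-(2,4-dibromophenoxy)phenol | Oc1cc(Br)ccc1Oc1ccc(Br)cc1Br | intermediate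
9 | 2,3-dibromo-6-(2,4-dibromophenoxy)phenol | Oc1c(Oc2ccc(Br)cc2Br)ccc(Br)c1Br | target

Total step count: 4
Longest linear sequence: 4 steps

Steps most likely to fail

1. Step 2. The number and placement of bromines may drift: a fourth substitution may set in before the third is complete, or attack on ring A may stray to C3 or C4, so that isomeric or over-brominated sulfonates accompany the product. The fallback sets out from 2 and comes back at 6; it brings the three bromines in with the building blocks and forms the ether bond last. Commercial 5-bromo-2-methoxyphenol is mesylated with 2 (Et3N, CH2Cl2, 0 °C) to 5-bromo-2-methoxyphenyl methanesulfonate F1. BBr3 (CH2Cl2, −78 °C to rt) then removes the methyl group, to which the sulfonate is inert, giving 5-bromo-2-hydroxyphenyl methanesulfonate F2. Separately, 2,4-dibromo-1-iodobenzene and 1,3-dibromobenzene (mCPBA, TfOH, CH2Cl2) are joined to bis(2,4-dibromophenyl)iodonium trifluoromethanesulfonate F3. Metal-free O-arylation of F2 with F3 (t-BuOK, THF, rt to 40 °C) should then give 6, after which steps 3 and 4 follow unchanged.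

2. Step 4. Bromine may be delivered to the wrong site: C6 is squeezed between the hydroxyl and the C5 bromine, so attack para to the hydroxyl at C4, or a second bromination, may compete. The fallback sets out from 1 and comes back at 9; it installs the ortho bromine first, where its site is unhindered. Compound 1 with Br2 and t-BuNH2 (toluene, −70 °C) should give 2-bromo-6-phenoxyphenol F4, as in the ortho-bromination of 2-alkoxyphenols, and any para isomer is removed at this cheap stage. Mesylation with 2 (Et3N, CH2Cl2) gives 2-bromo-6-phenoxyphenyl methanesulfonate F5. Three-fold bromination under the conditions of step 2, with the C6 bromine as a spectator and C5 still para to the ether oxygen, should give 2,3-dibromo-6-(2,4-dibromophenoxy)phenyl methanesulfonate F6. Hydrolysis under the conditions of step 3 then gives 9.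

3. Step 3. The S–O cleavage may stall, or, if the alkali is forced, hydroxide may begin to attack the brominated rings. The fallback sets out from 1 and comes back at 8; it uses a mask that comes off at room temperature from the start. Compound 1 with Tf2O and pyridine (CH2Cl2, 0 °C) gives 2-phenoxyphenyl trifluoromethanesulfonate F7. Bromination under the conditions of step 2, where the triflyloxy group deactivates C4 even more strongly, should give 5-bromo-2-(2,4-dibromophenoxy)phenyl trifluoromethanesulfonate F8. Et4NOH (aq) in 1,4-dioxane at rt then cleaves the aryl triflate to 8.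

Further compounds
F1 | step 2 | 5-bromo-2-methoxyphenyl methanesulfonate | COc1ccc(Br)cc1OS(C)(=O)=O
F2 | step 2 | 5-bromo-2-hydroxyphenyl methanesulfonate | CS(=O)(=O)Oc1cc(Br)ccc1O
F3 | step 2 | bis(2,4-dibromophenyl)iodonium trifluoromethanesulfonate | Brc1ccc([I+]c2ccc(Br)cc2Br)c(Br)c1.[O-]S(=O)(=O)C(F)(F)F
F4 | step 4 | 2-bromo-6-phenoxyphenol | Oc1c(Br)cccc1Oc1ccccc1
F5 | step 4 | 2-bromo-6-phenoxyphenyl methanesulfonate | CS(=O)(=O)Oc1c(Br)cccc1Oc1ccccc1
F6 | step 4 | 2,3-dibromo-6-(2,4-dibromophenoxy)phenyl methanesulfonate | CS(=O)(=O)Oc1c(Br)c(Br)ccc1Oc1ccc(Br)cc1Br
F7 | step 3 | 2-phenoxyphenyl trifluoromethanesulfonate | O=S(=O)(Oc1ccccc1Oc1ccccc1)C(F)(F)F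
F8 | step 3 | 5-bromo-2-(2,4-dibromophenoxy)phenyl trifluoromethanesulfonate | O=S(=O)(Oc1cc(Br)ccc1Oc1ccc(Br)cc1Br)C(F)(F)F
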